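- Molar per hour is the unit for your quick number, because the question is how fast the solution gains and loses starting material.

solid substrate 1.0 M; time 10 d

    starting material ⇌ ring (K1 = 1.72, k1 = 0.0336 h⁻¹)
    2 starting material → open dimer (k2 = 0.0554 M⁻¹ h⁻¹)
    starting material + open dimer → open trimer (k3 = 0.00382 M⁻¹ h⁻¹)
    solid substrate ⇌ starting material, rate k4*(cs4 - [starting material]) while solid is left; crystals form when [starting material] > cs4 (cs4 = 0.23 M, k4 = 0.0305 h⁻¹)

- ring at 10 d, in percent of the solid substrate charged
- concentration of starting material in solution at 10 d, in percent of saturation

- percentages count the solid substrate that a species holds: one open dimer counts as two
- percentages count the solid substrate that a species holds: one open trimer counts as three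
- a step written with two of one species runs at k times the square of its concentration and takes two of it each time
- solid, in amounts per volume of the solution: solid substrate
- at the start none of the solid substrate is in solution
- starting material means what is dissolved; the solid is not counted in it
- run time (flask): 10 d

- A first hunch of our own puts the ring at K1 times saturation, which is 39.6% of the charge.
- We expect less: at c(starting material) = 0.23 M the dissolving delivers nothing, while step 2 still takes 0.00586 M h⁻¹.
- The relaxation half-life of starting material and ring is 0.544 d, which is short against 10 d, so the run lasts 18.4 of them. We therefore take the ring as following K1 times c(starting material), with little net flow through step 1.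
- We drop step 3, because its constant is much smaller than that of step 2.
- That leaves a quasi-steady state: dissolving equals dimer formation, k4 × (cs4 − c) = 2 × k2 × c × c, with c standing for c(starting material). With the concentration h = k4/(2 × k2), here 0.275 M, its root is the plateau level c*, the concentration at which supply and dimer formation balance, 0.149 M.
- This assumes that solid substrate is still present at 10 d.
- Our answer for the ring is K1 × c*, or 25.7% of the charge, and starting material stands at c*/cs4, or 64.9% of saturation.
- The forecast gives 23.9% and 62.6%, reached by “Stepping by hand”.
- The flask gives ring at 23.7% of the charge and starting material at 62.4% of saturation, with solid substrate still at 20.1% of the charge at 10.0 d. A neighbouring flask charged with 1.7 M of solid substrate and read at the same time has the same c*, so K1 × c* divided by its charge gives 15.1%, and that flask holds ring at 13.9% of its charge.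

(The rate constants were chosen freely; the run is a simulation.)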